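**Retrosynthetic overview**
- Target (ent-copalyl hydrogen malonate, 5R,9R,10R) ⇒ its acyclic isomer, (2E,6E,10E)-geranylgeranyl hydrogen malonate. Both rings are opened (C9–C10 and C4–C5, labdane numbering) and H is moved from C3 back to C17. In the forward sense this is a proton-initiated, cyclase-like bicyclisation run as the last step on the intact half-ester.
- Acyclic half-malonate ⇒ (2E,6E,10E)-geranylgeraniol + Meldrum's acid (acyl C–O bond).
- Ring order, forward: protonation at C3, ring A (C4–C5) first, ring B (C9–C10) second, then loss of H from C17. C5, C9 and C10 are all set in this one step.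

**Assumptions**
- (2E,6E,10E)-Geranylgeraniol (annatto-derived, sold in bulk) is taken as a cheap commercial starting material.
- IDPi-A is a confined BINOL-derived imidodiphosphorimidate Brønsted acid (3,3'-aryl groups, N-perfluoroarylsulfonyl inner groups). Its handedness is fixed operationally as the mirror image of the antipode that converts (3E,7E)-homofarnesol into natural (−)-ambrox, so that the 5R,10R series results; if the sense is reversed for this substrate, the other antipode is used.

**Route**

Step 1
Reactants: 1 (2E,6E,10E)-geranylgeraniol; 2 Meldrum's acid (2,2-dimethyl-1,3-dioxane-4,6-dione)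
Product: 3 (2E,6E,10E)-geranylgeranyl hydrogen malonate
Conditions: 2 (1.1 equiv), toluene, 95 °C, 5 h
Reagents that add atoms: Meldrum's acid (compound 2), CC1(C)OC(=O)CC(=O)O1
Why: Alcoholysis of Meldrum's acid (thermal acyl transfer with ring opening and loss of acetone) gives the malonic half-ester of a primary alcohol in one operation without a protecting group; no stereocentre is formed and the E-alkenes are not touched at this acidity and temperature.

Step 2
Reactants: 3 (2E,6E,10E)-geranylgeranyl hydrogen malonate
Product: 5 ent-copalyl hydrogen malonate [(5R,9R,10R)-labda-8(17),13E-dien-15-yl hydrogen malonate; target], via bicyclic C8 cation 4 (not isolated)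
Conditions: IDPi-A (5 mol%), (CF3)3COH/CH2Cl2 3:1, −30 °C, 48 h; then Et3N
Reagents that add atoms: none
Why: Proposed new method: the confined chiral acid protonates the terminal alkene of the all-chair folded tetraene on one enantiotopic face (C3–H), and two anti additions across the E-alkenes (Stork–Eschenmoser course) close ring A (C4–C5) and then ring B (C9–C10), setting C5, C10 and C9 together as the trans-decalin with equatorial side chain; the tertiary C8 cation 4 finds no nucleophile in the non-nucleophilic fluorinated alcohol, its 13,14-alkene is deactivated by the allylic ester oxygen, and the bulky catalyst anion removes the most exposed proton (C17 methyl) to give the exocyclic alkene and return the acid, while low temperature and low acid loading slow reprotonation to the endocyclic isomers; allylic esters are known to survive even fluorosulfonic acid cyclisations at low temperature, and a free carboxylic acid is tolerated by this catalyst class; closest known reaction type: imidodiphosphorimidate-catalysed asymmetric proton-initiated polyene cyclisation of homofarnesol-type substrates in fluorinated alcohols, and mechanistically the ent-copalyl diphosphate synthase reaction.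

**Compound list**
1 | (2E,6E,10E)-geranylgeraniol; (2E,6E,10E)-3,7,11,15-tetramethylhexadeca-2,6,10,14-tetraen-1-ol | CC(C)=CCC/C(C)=C/CC/C(C)=C/CC/C(C)=C/CO | starting material
2 | Meldrum's acid; 2,2-dimethyl-1,3-dioxane-4,6-dione | CC1(C)OC(=O)CC(=O)O1 | starting material
3 | (2E,6E,10E)-geranylgeranyl hydrogen malonate; 3-oxo-3-{[(2E,6E,10E)-3,7,11,15-tetramethylhexadeca-2,6,10,14-tetraen-1-yl]oxy}propanoic acid | CC(C)=CCC/C(C)=C/CC/C(C)=C/CC/C(C)=C/COC(=O)CC(=O)O | intermediate
4 | (5R,9R,10S)-15-(carboxyacetoxy)labd-13E-en-8-yl cation; tertiary C8 carbocation, ion pair with the catalyst anion | C[C+]1CC[C@@H]2C(C)(C)CCC[C@@]2(C)[C@@H]1CC/C(C)=C/COC(=O)CC(=O)O | intermediate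
5 | ent-copalyl hydrogen malonate; 3-{[(2E)-3-methyl-5-[(1R,4aR,8aR)-5,5,8a-trimethyl-2-methylidenedecahydronaphthalen-1-yl]pent-2-en-1-yl]oxy}-3-oxopropanoic acid | C=C1CC[C@@H]2C(C)(C)CCC[C@@]2(C)[C@@H]1CC/C(C)=C/COC(=O)CC(=O)O | target

**Totals**
Total step count: 2. Longest linear sequence: 2 (from 1).

**Steps most likely to fail**
The route has only two steps, so both are ranked, the riskier first.

1. Step 2 is the main risk. The face selectivity of the chiral acid is untested for a substrate that ends in elimination rather than in capture by a hydroxyl group. The termination may give the 7-ene and 8(9)-ene isomers alongside the 8(17)-ene (separable on AgNO3–silica). The cascade may stop at the monocycle or go on to the tricyclic isocopalane, and the allylic ester may ionise.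
Fallback (sets out from 1, comes back at 5): the ring closure is handed to the cyclase itself. 1 is converted with NCS/Me2S (CH2Cl2, −30 to 0 °C) into (2E,6E,10E)-geranylgeranyl chloride F1. Displacement with (Bu4N)3HP2O7 in MeCN and cation exchange to the ammonium salt gives (2E,6E,10E)-geranylgeranyl diphosphate F2. Recombinant ent-copalyl diphosphate synthase (Arabidopsis thaliana enzyme expressed in E. coli, 0.1 mM MgCl2, pH 7.5, 30 °C) converts F2 into ent-copalyl diphosphate F3; the enzyme fixes the face of protonation, the stop after ring B and the loss of the C17 proton. Alkaline phosphatase (pH 8.5) frees ent-copalol F4, and F4 with Meldrum's acid 2 (toluene, 80 °C) gives 5.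

2. Step 1 is the lesser risk. Hot, weakly acidic conditions could cause some allylic transposition or dehydration of the tetraene alcohol, and the half-ester could decarboxylate to the acetate if overheated.
Fallback (sets out from 1, comes back at 3): the ester C–O bond is made by alkylating a carboxylate instead of by acyl transfer. PBr3 (Et2O, −10 °C) turns 1 into (2E,6E,10E)-geranylgeranyl bromide F5. F5 then alkylates CsO2CCH2CO2H on oxygen (malonic acid 4 equiv, Cs2CO3 2 equiv, DMF, 0 °C to rt, then dilute citric acid) to give 3 without heating. The excess hydrogen malonate keeps dialkylation low, and the CH2 of the carboxylate salt is not deprotonated, so there is no C-alkylation.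

**Further compounds**
F1 | step 2 | (2E,6E,10E)-geranylgeranyl chloride | CC(C)=CCC/C(C)=C/CC/C(C)=C/CC/C(C)=C/CCl
F2 | step 2 | (2E,6E,10E)-geranylgeranyl diphosphate (acid form; handled as the ammonium salt) | CC(C)=CCC/C(C)=C/CC/C(C)=C/CC/C(C)=C/COP(=O)(O)OP(=O)(O)O
F3 | step 2 | ent-copalyl diphosphate (acid form) | C=C1CC[C@@H]2C(C)(C)CCC[C@@]2(C)[C@@H]1CC/C(C)=C/COP(=O)(O)OP(=O)(O)O
F4 | step 2 | ent-copalol; (5R,9R,10R)-labda-8(17),13E-dien-15-ol | C=C1CC[C@@H]2C(C)(C)CCC[C@@]2(C)[C@@H]1CC/C(C)=C/CO
F5 | step 1 | (2E,6E,10E)-geranylgeranyl bromide | CC(C)=CCC/C(C)=C/CC/C(C)=C/CC/C(C)=C/CBr
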